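## Retrosynthetic overview

- The target is opened in its last operation to one open-chain epoxy triol aldehyde: MnO2 oxidative lactonisation of a (Z)-ene-1,4-diol gives the butenolide, SmI2 ketyl–olefin closure of C7–C8 gives the ten-membered ring (C7, C8, C11 set), and the samarium alkoxide is tigloylated.
- That precursor comes from a seven-membered lactone tether opened by i-Bu2AlH (C8 aldehyde plus free C3 hydroxyl, Z-C1=C10 already in place) and a C6–C7 Nozaki–Hiyama–Kishi coupling with a (Z)-iodoalkene; C6 is set by oxidation and CBS reduction.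
- The lactone tether comes from ring-closing metathesis of a methallyl ester on the C3 hydroxyl; the ring forces the Z olefin.
- The epoxide comes from Sharpless epoxidation of an allylic diol; C3 comes from Keck allylation of (E)-4-acetoxy-2-methylbut-2-enal.
- Ring order: epoxide, then the temporary seven-membered lactone (opened again), then butenolide and ten-membered carbocycle together in the final operation.

Assumption: atom labels C1–C15 are the germacrane numbers of the target (C6 bears the lactone oxygen, C8 the tiglate, C3 the free hydroxyl, C12 the lactone carbonyl).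
Assumption: (E)-4-acetoxy-2-methylbut-2-enal, the C5 aldehyde of vitamin A manufacture, is bought.
Assumption: the hydroxy aldehydes of the last two stages are drawn open-chain although they equilibrate with a seven-membered lactol that reacts through the open form.

## Route

Step 1
Reactants: 1 (E)-4-acetoxy-2-methylbut-2-enal
Product: 3 (2E,4S)-3-methylhepta-2,6-diene-1,4-diol, via acetate alcohol 2 (not isolated)
Conditions: (S)-BINOL (20 mol%), Ti(OiPr)4 (10 mol%), 4 Å MS, allylSnBu3, CH2Cl2, −20 °C; then K2CO3 (cat.), MeOH, rt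
Reagents that add atoms: allyltributylstannane, C=CC[Sn](CCCC)(CCCC)CCCC
Why: Keck asymmetric allylation: the (S)-BINOL–Ti(OiPr)4 complex delivers the allyl group to the Si face of the enal carbonyl and sets C3 as S, and the K2CO3-catalysed methanolysis then frees the primary allylic alcohol that directs the next step.

Step 2
Reactants: 3 (2E,4S)-3-methylhepta-2,6-diene-1,4-diol
Product: 4 [(2R,3R)-3-[(1S)-1-hydroxybut-3-en-1-yl]-3-methyloxiran-2-yl]methanol
Conditions: Ti(OiPr)4 (20 mol%), D-(−)-DIPT (25 mol%), t-BuOOH, 4 Å MS, CH2Cl2, −25 °C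
Reagents that add atoms: tert-butyl hydroperoxide, CC(C)(C)OO
Why: Katsuki–Sharpless asymmetric epoxidation directed by the primary allylic hydroxyl: D-(−)-DIPT places the oxygen on the face that gives the 4R,5R epoxide under reagent control, while the 3S secondary hydroxyl is in the slow-reacting series for this tartrate and the remote vinyl group is inert.

Step 3
Reactants: 4 [(2R,3R)-3-[(1S)-1-hydroxybut-3-en-1-yl]-3-methyloxiran-2-yl]methanol
Product: 5 (2S,3R)-3-[(1S)-1-hydroxybut-3-en-1-yl]-3-methyloxirane-2-carbaldehyde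
Conditions: TEMPO (10 mol%), PhI(OAc)2, CH2Cl2, rt
Reagents that add atoms: none
Why: The TEMPO/PhI(OAc)2 oxoammonium oxidation takes the primary alcohol to the aldehyde and leaves the hindered secondary C3 hydroxyl, the epoxide and all stereocentres untouched.

Step 4
Reactants: 5 (2S,3R)-3-[(1S)-1-hydroxybut-3-en-1-yl]-3-methyloxirane-2-carbaldehyde; 6 3-methylbut-3-enoic acid
Product: 7 (1S)-1-[(2R,3S)-3-formyl-2-methyloxiran-2-yl]but-3-en-1-yl 3-methylbut-3-enoate
Conditions: DCC, DMAP (10 mol%), CH2Cl2, 0 °C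
Reagents that add atoms: none
Why: Steglich esterification of the only free hydroxyl installs the methallyl tether without touching a stereocentre, and low temperature with catalytic DMAP keeps the β,γ-unsaturated acid out of conjugation.

Step 5
Reactants: 7 (1S)-1-[(2R,3S)-3-formyl-2-methyloxiran-2-yl]but-3-en-1-yl 3-methylbut-3-enoate
Product: 8 (7S)-7-[(2R,3S)-3-formyl-2-methyloxiran-2-yl]-4-methyl-6,7-dihydrooxepin-2(3H)-one
Conditions: second-generation Grubbs catalyst (5 mol%), 1,4-benzoquinone (10 mol%), CH2Cl2 (2 mM), 40 °C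
Reagents that add atoms: none
Why: Ring-closing metathesis joins the allyl and methallyl termini, and because a seven-membered ring can hold only a cis double bond the trisubstituted C1=C10 olefin is fixed as Z.

Step 6
Reactants: 9 prop-2-yn-1-ol
Product: 11 (2Z)-3-iodo-2-methylprop-2-en-1-ol, via alkenylmagnesium chelate 10 (not isolated)
Conditions: MeMgBr (2.3 equiv), CuI (10 mol%), THF, −10 °C to rt; then iodine, −40 °C
Reagents that add atoms: methylmagnesium bromide, C[Mg]Br; iodine, [I][I]
Why: Copper-catalysed anti-carbomagnesiation of the propargylic magnesium alkoxide (Duboudin reaction) gives a five-membered alkenylmagnesium chelate, and iodinolysis with retention gives only the Z iodide.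

Step 7
Reactants: 11 (2Z)-3-iodo-2-methylprop-2-en-1-ol
Product: 12 tert-butyl{[(2Z)-3-iodo-2-methylprop-2-en-1-yl]oxy}dimethylsilane
Conditions: TBSCl, imidazole, DMF, rt
Reagents that add atoms: tert-butyldimethylsilyl chloride, CC(C)(C)[Si](C)(C)Cl
Why: Standard Corey silylation of the primary alcohol protects the allylic oxygen through the coupling, oxidation and reduction steps.

Step 8
Reactants: 8 (7S)-7-[(2R,3S)-3-formyl-2-methyloxiran-2-yl]-4-methyl-6,7-dihydrooxepin-2(3H)-one; 12 tert-butyl{[(2Z)-3-iodo-2-methylprop-2-en-1-yl]oxy}dimethylsilane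
Product: 13 (7S)-7-[(2R,3R)-3-[(2Z)-4-(tert-butyldimethylsilyloxy)-1-hydroxy-3-methylbut-2-en-1-yl]-2-methyloxiran-2-yl]-4-methyl-6,7-dihydrooxepin-2(3H)-one (both C6 epimers)
Conditions: CrCl2 (4 equiv), NiCl2 (2 mol%), DMSO, rt
Reagents that add atoms: none
Why: Nozaki–Hiyama–Kishi coupling: the alkenylchromium forms with retention of the Z geometry and adds only to the aldehyde (lactone and epoxide inert) to make the C6–C7 bond, and the C6 mixture is corrected in the next two steps.

Step 9
Reactants: 13 (7S)-7-[(2R,3R)-3-[(2Z)-4-(tert-butyldimethylsilyloxy)-1-hydroxy-3-methylbut-2-en-1-yl]-2-methyloxiran-2-yl]-4-methyl-6,7-dihydrooxepin-2(3H)-one (both C6 epimers)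
Product: 14 (7S)-7-[(2R,3S)-3-[(2Z)-4-(tert-butyldimethylsilyloxy)-3-methylbut-2-enoyl]-2-methyloxiran-2-yl]-4-methyl-6,7-dihydrooxepin-2(3H)-one
Conditions: MnO2, CH2Cl2, rt
Reagents that add atoms: none
Why: MnO2 allylic oxidation converts both carbinol epimers into one enone under neutral conditions that leave the Z olefin, the epoxide and the lactone untouched.

Step 10
Reactants: 14 (7S)-7-[(2R,3S)-3-[(2Z)-4-(tert-butyldimethylsilyloxy)-3-methylbut-2-enoyl]-2-methyloxiran-2-yl]-4-methyl-6,7-dihydrooxepin-2(3H)-one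
Product: 15 (7S)-7-[(2R,3R)-3-[(1S,2Z)-4-(tert-butyldimethylsilyloxy)-1-hydroxy-3-methylbut-2-en-1-yl]-2-methyloxiran-2-yl]-4-methyl-6,7-dihydrooxepin-2(3H)-one
Conditions: (S)-Me-CBS (20 mol%), catecholborane, toluene, −78 °C
Reagents that add atoms: none
Why: Corey–Bakshi–Shibata reduction: the (S)-oxazaborolidine delivers hydride to the face that gives 6S with the alkenyl group as the large substituent, which matches the Felkin–Anh preference of the α,β-epoxy ketone (hydroxyl threo to the epoxide oxygen).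

Step 11
Reactants: 15 (7S)-7-[(2R,3R)-3-[(1S,2Z)-4-(tert-butyldimethylsilyloxy)-1-hydroxy-3-methylbut-2-en-1-yl]-2-methyloxiran-2-yl]-4-methyl-6,7-dihydrooxepin-2(3H)-one
Product: 16 (7S)-7-[(2R,3R)-3-[(1S,2Z)-1,4-dihydroxy-3-methylbut-2-en-1-yl]-2-methyloxiran-2-yl]-4-methyl-6,7-dihydrooxepin-2(3H)-one
Conditions: HF·pyridine, pyridine, THF, 0 °C
Reagents that add atoms: none
Why: Fluoride-mediated desilylation frees the primary allylic alcohol, and buffered HF·pyridine is mild enough for the epoxide and the lactone.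

Step 12
Reactants: 16 (7S)-7-[(2R,3R)-3-[(1S,2Z)-1,4-dihydroxy-3-methylbut-2-en-1-yl]-2-methyloxiran-2-yl]-4-methyl-6,7-dihydrooxepin-2(3H)-one
Product: 17 (3Z,6S)-6-[(2R,3R)-3-[(1S,2Z)-1,4-dihydroxy-3-methylbut-2-en-1-yl]-2-methyloxiran-2-yl]-6-hydroxy-3-methylhex-3-enal
Conditions: i-Bu2AlH (3.2 equiv), CH2Cl2, −78 °C; Rochelle salt
Reagents that add atoms: none
Why: i-Bu2AlH partial reduction of a lactone: the tetrahedral aluminium lactolate is stable at −78 °C and gives on work-up the lactol, that is the C8 aldehyde plus the free C3 hydroxyl, with no stereocentre changed.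

Step 13
Reactants: 17 (3Z,6S)-6-[(2R,3R)-3-[(1S,2Z)-1,4-dihydroxy-3-methylbut-2-en-1-yl]-2-methyloxiran-2-yl]-6-hydroxy-3-methylhex-3-enal
Product: 20 (1(10)Z)-4α,5β-epoxy-3β-hydroxy-8β-[(E)-2-methylbut-2-enoyloxy]-11αH-germacr-1(10)-en-12,6α-olide, via butenolide aldehyde 18 (not isolated), via samarium alkoxide 19 (not isolated)
Conditions: MnO2, CH2Cl2, rt, filter, evaporate; then SmI2 (2.5 equiv), t-BuOH (2 equiv), THF (3 mM), −78 °C; then tigloyl chloride, −78 to 0 °C
Reagents that add atoms: (E)-2-methylbut-2-enoyl chloride (tigloyl chloride), C/C=C(\C)C(Cl)=O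
Why: Proposed new method: MnO2 oxidises the primary allylic alcohol to the (Z)-enal, whose lactol with the C6 hydroxyl is oxidised on to butenolide 18; SmI2 then turns the C8 aldehyde into a ketyl that adds 10-exo to the butenolide β-carbon C7 anti to the C6 substituent (6,7-trans), t-BuOH protonates the trivalent samarium lactone enolate on the face away from the new C7–C8 bond (11R, methyl cis to C8), samarium bridging the ketyl oxygen and the lactone carbonyl is expected to favour the 8β alkoxide (8R), and this alkoxide rather than the neutral hindered C3 hydroxyl is acylated by tigloyl chloride; the closest known reaction types are the MnO2 oxidative lactonisation of (Z)-2-ene-1,4-diols and the SmI2 ketyl–olefin cyclisation onto unsaturated lactones with in situ O-acylation, here extended to a ten-membered ring.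

## Compound list

1 | (E)-4-acetoxy-2-methylbut-2-enal | CC(=O)OC/C=C(\C)C=O | starting material
2 | (2E,4S)-4-hydroxy-3-methylhepta-2,6-dien-1-yl acetate | C=CC[C@H](O)/C(C)=C/COC(C)=O | intermediate
3 | (2E,4S)-3-methylhepta-2,6-diene-1,4-diol | C=CC[C@H](O)/C(C)=C/CO | intermediate
4 | [(2R,3R)-3-[(1S)-1-hydroxybut-3-en-1-yl]-3-methyloxiran-2-yl]methanol | C=CC[C@H](O)[C@@]1(C)O[C@@H]1CO | intermediate
5 | (2S,3R)-3-[(1S)-1-hydroxybut-3-en-1-yl]-3-methyloxirane-2-carbaldehyde | C=CC[C@H](O)[C@@]1(C)O[C@@H]1C=O | intermediate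
6 | 3-methylbut-3-enoic acid | CC(=C)CC(=O)O | starting material
7 | (1S)-1-[(2R,3S)-3-formyl-2-methyloxiran-2-yl]but-3-en-1-yl 3-methylbut-3-enoate | C=CC[C@H](OC(=O)CC(C)=C)[C@@]1(C)O[C@@H]1C=O | intermediate
8 | (7S)-7-[(2R,3S)-3-formyl-2-methyloxiran-2-yl]-4-methyl-6,7-dihydrooxepin-2(3H)-one (Z ring olefin) | O=C1C/C(C)=C\C[C@H](O1)[C@@]2(C)O[C@@H]2C=O | intermediate
9 | prop-2-yn-1-ol | C#CCO | starting material
10 | (Z)-BrMg–CH=C(CH3)–CH2–OMgBr, alkenylmagnesium chelate | Br[Mg]/C=C(/C)CO[Mg]Br | intermediate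
11 | (2Z)-3-iodo-2-methylprop-2-en-1-ol | I/C=C(/C)CO | intermediate
12 | tert-butyl{[(2Z)-3-iodo-2-methylprop-2-en-1-yl]oxy}dimethylsilane | I/C=C(/C)CO[Si](C)(C)C(C)(C)C | intermediate
13 | (7S)-7-[(2R,3R)-3-[(2Z)-4-(tert-butyldimethylsilyloxy)-1-hydroxy-3-methylbut-2-en-1-yl]-2-methyloxiran-2-yl]-4-methyl-6,7-dihydrooxepin-2(3H)-one, both C6 carbinol epimers | O=C1C/C(C)=C\C[C@H](O1)[C@@]2(C)O[C@@H]2C(O)/C=C(/C)CO[Si](C)(C)C(C)(C)C | intermediate
14 | (7S)-7-[(2R,3S)-3-[(2Z)-4-(tert-butyldimethylsilyloxy)-3-methylbut-2-enoyl]-2-methyloxiran-2-yl]-4-methyl-6,7-dihydrooxepin-2(3H)-one | O=C1C/C(C)=C\C[C@H](O1)[C@@]2(C)O[C@@H]2C(=O)/C=C(/C)CO[Si](C)(C)C(C)(C)C | intermediate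
15 | (7S)-7-[(2R,3R)-3-[(1S,2Z)-4-(tert-butyldimethylsilyloxy)-1-hydroxy-3-methylbut-2-en-1-yl]-2-methyloxiran-2-yl]-4-methyl-6,7-dihydrooxepin-2(3H)-one | O=C1C/C(C)=C\C[C@H](O1)[C@@]2(C)O[C@@H]2[C@@H](O)/C=C(/C)CO[Si](C)(C)C(C)(C)C | intermediate
16 | (7S)-7-[(2R,3R)-3-[(1S,2Z)-1,4-dihydroxy-3-methylbut-2-en-1-yl]-2-methyloxiran-2-yl]-4-methyl-6,7-dihydrooxepin-2(3H)-one | O=C1C/C(C)=C\C[C@H](O1)[C@@]2(C)O[C@@H]2[C@@H](O)/C=C(/C)CO | intermediate
17 | (3Z,6S)-6-[(2R,3R)-3-[(1S,2Z)-1,4-dihydroxy-3-methylbut-2-en-1-yl]-2-methyloxiran-2-yl]-6-hydroxy-3-methylhex-3-enal (open-chain form) | O=CC/C(C)=C\C[C@H](O)[C@@]1(C)O[C@@H]1[C@@H](O)/C=C(/C)CO | intermediate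
18 | (3Z,6S)-6-hydroxy-3-methyl-6-[(2R,3R)-2-methyl-3-[(2S)-4-methyl-5-oxo-2,5-dihydrofuran-2-yl]oxiran-2-yl]hex-3-enal | O=CC/C(C)=C\C[C@H](O)[C@@]1(C)O[C@@H]1[C@H]1OC(=O)C(C)=C1 | intermediate
19 | O8–SmI2 alkoxide of 4α,5β-epoxy-3β,8β-dihydroxy-11αH-germacr-1(10)Z-en-12,6α-olide | I[Sm](I)O[C@@H]1C/C(C)=C\C[C@H](O)[C@@]2(C)O[C@@H]2[C@H]2OC(=O)[C@H](C)[C@@H]21 | intermediate
20 | (1(10)Z,3S,4R,5R,6S,7R,8R,11R)-4,5-epoxy-3-hydroxy-8-[(E)-2-methylbut-2-enoyloxy]germacr-1(10)-en-12,6-olide (CNP0265652.4) | C/C=C(\C)C(=O)O[C@@H]1C/C(C)=C\C[C@H](O)[C@@]2(C)O[C@@H]2[C@H]2OC(=O)[C@H](C)[C@@H]21 | target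

## Step count and risks

Total step count: 13. Longest linear sequence: 11 steps (steps 1–5 and 8–13, from compound 1).

Most likely to fail, step 13. The ten-membered ketyl–olefin closure may lose to simple reduction or pinacol coupling, the C8 configuration rests on a chelation argument, and MnO2 may oxidise the C8 lactol back to a lactone.

Second, step 5. The ester prefers an s-trans shape that disfavours closure of the seven-membered lactone, and the β,γ-olefin may move into conjugation. The fallback sets out from 5 and comes back at 8. Treat 5 with Ph2SiCl2 and imidazole, then 3-methylbut-3-en-1-ol, to give (1S)-1-[(2S,3S)-3-formyl-2-methyloxiran-2-yl]but-3-en-1-yl 3-methylbut-3-en-1-yl diphenylsilyl ketal F1. Ring-closing metathesis with the second-generation Grubbs catalyst gives the nine-membered cyclic silyl ketal with the Z-trisubstituted olefin F2. HF·pyridine gives (2S,3R)-3-[(1S,3Z)-1,6-dihydroxy-4-methylhex-3-en-1-yl]-3-methyloxirane-2-carbaldehyde F3. TEMPO/PhI(OAc)2 then oxidises the primary alcohol, and the lactol it forms with the C3 hydroxyl, on to lactone 8.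

Third, step 10. The epoxide-bearing carbon may not behave as the small group, so the 6S selectivity of the CBS reduction could be low. The fallback sets out from 8 and 12 and comes back at 15. Couple them in a catalytic asymmetric Nozaki–Hiyama–Kishi reaction (CrCl2, NiCl2, chiral sulfonamide ligand, Mn, TMSCl) so that the ligand sets C6 as S while the C6–C7 bond forms; steps 9 and 10 drop out and no new compound arises.

Further compounds
F1 | step 5 | (1S)-1-[(2S,3S)-3-formyl-2-methyloxiran-2-yl]but-3-en-1-yl 3-methylbut-3-en-1-yl diphenylsilyl ketal | C=CC[C@H](O[Si](c1ccccc1)(c1ccccc1)OCCC(C)=C)[C@@]1(C)O[C@@H]1C=O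
F2 | step 5 | nine-membered cyclic diphenylsilyl ketal of the C3 and C8 oxygens with Z-C1=C10 olefin, bearing the (2S,3S)-3-formyl-2-methyloxiran-2-yl group at C3 | C1C/C(C)=C\C[C@H](O[Si](c2ccccc2)(c2ccccc2)O1)[C@@]3(C)O[C@@H]3C=O
F3 | step 5 | (2S,3R)-3-[(1S,3Z)-1,6-dihydroxy-4-methylhex-3-en-1-yl]-3-methyloxirane-2-carbaldehyde | OCC/C(C)=C\C[C@H](O)[C@@]1(C)O[C@@H]1C=O
F0 | step 10 | none | none
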